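With a slow feed it is tempting to run the lag of a side product on the flask's clock, so first ask whose clock the lag keeps.

| setting | alpha | theta | eta | gamma | alder | birch | larch |
|---|---|---|---|---|---|---|---|
| substrate | 1 mM | 1 mM | 1 mM | 0.50 mM | 1.0 mM (fed, over 2.0 min) | 1.0 mM | 1.0 mM |
| reagent | 0.90 equiv | 0.45 equiv | 1.8 equiv | 0.90 equiv | 0.900 equiv | 0.900 equiv | 0.900 equiv (fed, over 2.0 min) |
| remark | run made earlier | run made earlier | run made earlier | run made earlier | all else is in the flask from the start; the feed brings no volume worth counting | everything together at the start | all else is in the flask from the start; the feed brings no volume worth counting |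
| time |  |  |  |  | 2.5 min | 2.5 min | 2.5 min |

alpha run (percent of the substrate charged)

| time / s | side product / % | target / % |
|---|---|---|
| 10.0 | 0 | 6.5 |
| 15.0 | 0 | 10.2 |
| 25.0 | 0.5 | 13.8 |
| 50.0 | 6.1 | 20.4 |
| 90.0 | 17.8 | 26.0 |

theta run (percent of the substrate charged)

| time / min | side product / % | target / % |
|---|---|---|
| 0.250 | 0.5 | 4.7 |
| 0.417 | 1.7 | 7.7 |
| 0.833 | 5.1 | 11.4 |
| 1.50 | 20.3 | 13.4 |
| 3.00 | 51.7 | 16.3 |

eta run (percent of the substrate charged)

| time / min | side product / % | target / % |
|---|---|---|
| 0.667 | 3.2 | 34.2 |
| 1.33 | 13.1 | 42.6 |
| 2.00 | 24.1 | 45.7 |
| 2.50 | 31.3 | 47.1 |
| 3.00 | 37.3 | 47.3 |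

gamma run (percent of the substrate charged)

| time / min | side product / % | target / % |
|---|---|---|
| 0.667 | 2.6 | 9.9 |
| 1.33 | 16.2 | 15.2 |
| 2.00 | 31.4 | 17.2 |
| 2.50 | 42.7 | 17.4 |
| 3.00 | 52.1 | 19.0 |

(each reading ± 0.5 percentage points)

- the flask that comes out highest in amount of side product, in percent of the substrate charged; "all alike" if 1.5 percentage points covers them all (alder / birch / larch / all alike)
- amount of side product at the end, in percent of the substrate charged, alder
- amount of side product at the end, in percent of the substrate charged, birch
- amount of side product at the end, in percent of the substrate charged, larch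



The runs give a ladder of times. Quickest is the target: alpha already reads 6.5% after 10.0 s. Next comes the lag (induction period) of the side product: alpha reads 0.5% at 25.0 s, then 6.1% at 50.0 s. Slower again is the feed, 2.0 min, which is longer than that lag, so the lag can restart within the feed.

Does it? At 90.0 s alpha reads 17.8% of side product. If the path to side product is close to first order, each portion of substrate runs its own course from its entry. For alder, where substrate is fed, I then subtract half the feed from the time asked, giving 1.50 min: the mean age of the charged substrate at the reading, its mean residence time. Gamma, with [substrate] halved, interpolates to 20.1% at that time, 2.3 percentage points above alpha's reading, so I keep that assumption as an approximation.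

Alpha's last reading falls at that age, so my reckoning for alder is 17.8%. Birch and larch hold their substrate from the start, so it is aged 2.5 min against alder's 1.50 min, and I put both above alder. I put larch, with its reagent fed, on top, since theta on 0.45 equiv of reagent reads 51.7% against 37.3% for eta on 1.8 equiv at 3.00 min.

The forecast gives 40.5% for alder, 40% for birch and 46% for larch, with larch highest, and states that “this clock is assumed to start at t = 0 in the fed flasks too”. On alder it differs from my reckoning, which is lower.

The flask gives 18.5% for alder, 38.4% for birch and 45.2% for larch, so larch is highest; the forecast stands 22 points too high on alder.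

substrate → intermediate A (k = 0.0161 /s); intermediate A → intermediate B (k = 0.0302 /s); substrate + reagent → target (k = 9.14 /M/s); intermediate B → side product (k = 0.0121 /s) At the end alder still holds 17% as substrate and 25.2% as intermediate B. My reckoning by the age of 1.50 min put alder's side product at 17.8%, 0.70 points from the computed value. Now take alder with 0.60 mM of substrate: time, feed and equivalents are held, so the age stays 1.50 min, and gamma, the nearer charge, gives 20.1%. The computed flask gives 19.8%.

Readings and results stem from a simulated flask with made-up constants, and the scatter is random.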